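**Plan**

- Retrosynthesis: remove the four O-protecting groups, take the four Z-alkenes (C5=C6, C8=C9, C11=C12, C14=C15; C1 is the ketone carbon) back to triple bonds, then cut C9–C10 of the tetrayne into a C1–C9 diynyl aryl ketone (fragment A) and a C10–C20 diynyl bromide (fragment B).
- Fragment A is cut further at C6–C7 (acetylide/propargyl bromide) and at the C1–aryl bond (aryllithium/Weinreb amide). Fragment B is cut at C13–C14 (acetylide/propargyl chloride) and at C15–C16 (acetylide/epoxide).
- Forward order of chain joining: aryl–C1, then C6–C7 (fragment A); C15–C16, then C13–C14 (fragment B); C9–C10 (union). No ring is formed; the benzene ring (ring A) is bought as phloroglucinol.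
- Enabling feature: C7, C10 and C13 are single CH2 groups between the double bonds, so at the alkyne oxidation level C9 is a terminal acetylide carbon and C10 a primary propargylic carbon. The C1 ketone is shielded by the two ortho oxygens of ring A.
- Stereochemistry: C17 (S) is bought in (S)-2-propyloxirane and is never a reacting centre. The four Z double bonds come from one syn semi-hydrogenation of the tetrayne (step 11).

Key step: step 10

Assumption: (S)-2-propyloxirane of high enantiomeric purity is taken as a purchasable building block.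

**Route**

Step 1
Reactants: 1 phloroglucinol (benzene-1,3,5-triol)
Product: 2 1,3,5-tris(methoxymethoxy)benzene
Conditions: MOMCl (3.6 equiv), i-Pr2NEt (4.5 equiv), CH2Cl2, 0 °C to rt
Reagents that add atoms: chloromethyl methyl ether (MOMCl), COCCl
Why: Williamson-type O-alkylation (MOM protection) of the three equivalent phenols with the amine base as HCl scavenger, giving acetals that later direct the ortho-lithiation and should survive organolithium, carbonate and hydrogenation conditions.

Step 2
Reactants: 3 hex-5-ynoic acid
Product: 5 N-methoxy-N-methylhex-5-ynamide, via hex-5-ynoyl imidazolide 4 (not isolated)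
Conditions: CDI (1.1 equiv), CH2Cl2, rt; then MeNH(OMe)·HCl (1.2 equiv), rt
Reagents that add atoms: N,O-dimethylhydroxylamine hydrochloride, CNOC.Cl
Why: Weinreb amide formation by CDI activation, in which the acid is converted to acyl imidazolide 4 with loss of CO2 and the hydroxylamine nitrogen then displaces imidazole, the terminal alkyne being inert.

Step 3
Reactants: 2 1,3,5-tris(methoxymethoxy)benzene; 5 N-methoxy-N-methylhex-5-ynamide
Product: 7 1-[2,4,6-tris(methoxymethoxy)phenyl]hex-5-yn-1-one, via 2,4,6-tris(methoxymethoxy)phenyllithium 6 (not isolated)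
Conditions: 2 (2.4 equiv), n-BuLi (2.3 equiv), THF, 0 °C; then 5 (1.0 equiv), −78 °C to 0 °C; then H2O
Reagents that add atoms: none
Why: Directed ortho-lithiation followed by Weinreb ketone synthesis, in which n-BuLi removes the ring hydrogen between two OMOM groups, one equivalent of 6 is spent on the acidic alkyne C–H (and returns as 2 on work-up), and the second adds to the amide to give a chelated tetrahedral adduct that cannot add again and collapses to ketone 7 on hydrolysis.

Step 4
Reactants: 7 1-[2,4,6-tris(methoxymethoxy)phenyl]hex-5-yn-1-one; 8 3-bromo-1-(trimethylsilyl)prop-1-yne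
Product: 11 9-(trimethylsilyl)-1-[2,4,6-tris(methoxymethoxy)phenyl]nona-5,8-diyn-1-one, via hexynyl ketone copper acetylide 9 (not isolated), via 3-iodo-1-(trimethylsilyl)prop-1-yne 10 (not isolated)
Conditions: CuI (1.0 equiv), NaI (1.0 equiv), Cs2CO3 (1.0 equiv), DMF, rt, under argon
Reagents that add atoms: none
Why: Copper-mediated acetylide–propargyl halide coupling (sp–sp3, SN2 at the CH2–halide carbon, which becomes C7), the silyl cap on 8 ensuring that the new 1,4-diyne cannot couple a second time, while the hindered C1 ketone is not enolised by carbonate.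

Step 5
Reactants: 11 9-(trimethylsilyl)-1-[2,4,6-tris(methoxymethoxy)phenyl]nona-5,8-diyn-1-one
Product: 12 1-[2,4,6-tris(methoxymethoxy)phenyl]nona-5,8-diyn-1-one
Conditions: TBAF (1.1 equiv), AcOH (1.1 equiv), THF, 0 °C
Reagents that add atoms: none
Why: Fluoride-induced protodesilylation of the alkynylsilane, buffered with AcOH so that the doubly propargylic C7 methylene is not deprotonated and no allene should form.

Step 6
Reactants: 13 (S)-2-propyloxirane; 14 lithium acetylide–ethylenediamine complex (LiC≡CH·H2NCH2CH2NH2)
Product: 15 (S)-hept-1-yn-4-ol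
Conditions: 14 (1.5 equiv), DMSO, 0 °C to rt; then H2O
Reagents that add atoms: none
Why: SN2 opening of the monosubstituted epoxide by acetylide at its unsubstituted CH2 carbon (C16), so that no bond at the stereocentre changes and the (S) epoxide gives the (S) homopropargylic alcohol that becomes C17 of the target.

Step 7
Reactants: 15 (S)-hept-1-yn-4-ol
Product: 16 (S)-tert-butyl(hept-1-yn-4-yloxy)dimethylsilane
Conditions: TBSCl (1.2 equiv), imidazole (2 equiv), DMF, rt
Reagents that add atoms: tert-butyldimethylsilyl chloride (TBSCl), CC(C)(C)[Si](C)(C)Cl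
Why: Standard silylation of the secondary alcohol, needed so that only the primary propargylic alcohol made in step 8 is brominated in step 9.

Step 8
Reactants: 16 (S)-tert-butyl(hept-1-yn-4-yloxy)dimethylsilane; 17 4-chlorobut-2-yn-1-ol
Product: 20 (S)-8-(tert-butyldimethylsilyloxy)undeca-2,5-diyn-1-ol, via silyloxyheptynyl copper acetylide 18 (not isolated), via 4-iodobut-2-yn-1-ol 19 (not isolated)
Conditions: 17 (1.2 equiv), CuI (1.0 equiv), NaI (1.0 equiv), Cs2CO3 (1.0 equiv), DMF, rt, under argon
Reagents that add atoms: none
Why: Copper-mediated acetylide–propargyl halide coupling of the same type as step 4, the chloride being activated by halide exchange to iodide 19 and the free primary hydroxyl being tolerated, which builds C13–C14 and installs C10 as CH2OH.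

Step 9
Reactants: 20 (S)-8-(tert-butyldimethylsilyloxy)undeca-2,5-diyn-1-ol
Product: 21 (S)-1-bromo-8-(tert-butyldimethylsilyloxy)undeca-2,5-diyne
Conditions: CBr4 (1.2 equiv), PPh3 (1.2 equiv), CH2Cl2, −20 to 0 °C
Reagents that add atoms: carbon tetrabromide, BrC(Br)(Br)Br
Why: Appel reaction, which converts the primary propargylic alcohol into the bromide under neutral conditions that leave the silyl ether and the base-sensitive 1,4-diyne untouched.

Step 10
Reactants: 12 1-[2,4,6-tris(methoxymethoxy)phenyl]nona-5,8-diyn-1-one; 21 (S)-1-bromo-8-(tert-butyldimethylsilyloxy)undeca-2,5-diyne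
Product: 24 (S)-17-(tert-butyldimethylsilyloxy)-1-[2,4,6-tris(methoxymethoxy)phenyl]icosa-5,8,11,14-tetrayn-1-one, via fragment A copper acetylide 22 (not isolated), via fragment B propargylic iodide 23 (not isolated)
Conditions: CuI (1.0 equiv), NaI (1.0 equiv), Cs2CO3 (1.0 equiv), degassed DMF, rt, under argon, dark
Reagents that add atoms: none
Why: Cs2CO3 removes the C9–H of 12 in the presence of CuI to give the monovalent copper acetylide 22, while NaI turns bromide 21 into the more reactive propargylic iodide 23; the acetylide carbon C9 then displaces iodide at the primary propargylic carbon C10 (SN2), which creates the C9–C10 bond and the complete C1–C20 chain at the tetrayne oxidation level. The closest known reaction type is the copper-mediated coupling of terminal alkynes with propargylic halides that is used to build methylene-interrupted polyynes of the arachidonate type. No ring is closed and no stereocentre is formed; the (S) centre at C17 lies six bonds from the reacting carbon and is not touched. The step needs attack at C10 and not at C12 (SN2 over SN2', which would give an allene), no prototropic isomerisation of the doubly propargylic CH2 groups C7, C10 and C13, and no oxidative dimerisation of the acetylide. These should be secured by the unhindered primary CH2–halide, by carbonate as the only base, by exclusion of oxygen, and by the C1 ketone being flanked by the 2,6-bis(methoxymethoxy) aryl ring, so that it neither enolises nor accepts acetylide. The alkyne oxidation level is the temporary helper: it makes C9 nucleophilic and C10 electrophilic, and all four triple bonds are taken to Z-alkenes together in step 11.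

Step 11
Reactants: 24 (S)-17-(tert-butyldimethylsilyloxy)-1-[2,4,6-tris(methoxymethoxy)phenyl]icosa-5,8,11,14-tetrayn-1-one
Product: 25 (S,5Z,8Z,11Z,14Z)-17-(tert-butyldimethylsilyloxy)-1-[2,4,6-tris(methoxymethoxy)phenyl]icosa-5,8,11,14-tetraen-1-one
Conditions: H2 (1 atm), nickel boride from Ni(OAc)2·4H2O and NaBH4 (cat.), ethylenediamine, EtOH, rt, stopped after uptake of 4 equiv H2
Reagents that add atoms: none
Why: Syn addition of H2 on nickel boride poisoned with ethylenediamine (P-2 nickel semi-hydrogenation) should convert each of the four triple bonds into a Z-alkene and stop there because the amine-modified surface binds alkenes weakly, while the hindered ketone, the acetals and the silyl ether are inert and C17 is unaffected.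

Step 12
Reactants: 25 (S,5Z,8Z,11Z,14Z)-17-(tert-butyldimethylsilyloxy)-1-[2,4,6-tris(methoxymethoxy)phenyl]icosa-5,8,11,14-tetraen-1-one
Product: 26 (S,5Z,8Z,11Z,14Z)-17-hydroxy-1-(2,4,6-trihydroxyphenyl)icosa-5,8,11,14-tetraen-1-one
Conditions: HCl (1.25 M in MeOH), 40 °C, under argon
Reagents that add atoms: none
Why: Acid-catalysed methanolysis (acetal exchange of the three MOM ethers to dimethoxymethane and solvolysis of the silyl ether) should free the four hydroxyls in one operation; methylene-interrupted Z-alkenes are not expected to migrate or isomerise in dilute methanolic HCl, and the secondary homoallylic carbinol does not ionise, so C17 keeps its (S) configuration.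

**Compound list**

1 | phloroglucinol (benzene-1,3,5-triol) | Oc1cc(O)cc(O)c1 | starting material
2 | 1,3,5-tris(methoxymethoxy)benzene | COCOc1cc(OCOC)cc(OCOC)c1 | intermediate
3 | hex-5-ynoic acid | C#CCCCC(=O)O | starting material
4 | hex-5-ynoyl imidazolide, 1-(1H-imidazol-1-yl)hex-5-yn-1-one | C#CCCCC(=O)n1ccnc1 | intermediate (not isolated)
5 | N-methoxy-N-methylhex-5-ynamide | C#CCCCC(=O)N(C)OC | intermediate
6 | 2,4,6-tris(methoxymethoxy)phenyllithium | [Li]c1c(OCOC)cc(OCOC)cc1OCOC | intermediate (not isolated)
7 | 1-[2,4,6-tris(methoxymethoxy)phenyl]hex-5-yn-1-one | C#CCCCC(=O)c1c(OCOC)cc(OCOC)cc1OCOC | intermediate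
8 | 3-bromo-1-(trimethylsilyl)prop-1-yne | C[Si](C)(C)C#CCBr | starting material
9 | hexynyl ketone copper acetylide (monovalent copper acetylide of 7) | [Cu]C#CCCCC(=O)c1c(OCOC)cc(OCOC)cc1OCOC | intermediate (not isolated)
10 | 3-iodo-1-(trimethylsilyl)prop-1-yne | C[Si](C)(C)C#CCI | intermediate (not isolated)
11 | 9-(trimethylsilyl)-1-[2,4,6-tris(methoxymethoxy)phenyl]nona-5,8-diyn-1-one | C[Si](C)(C)C#CCC#CCCCC(=O)c1c(OCOC)cc(OCOC)cc1OCOC | intermediate
12 | 1-[2,4,6-tris(methoxymethoxy)phenyl]nona-5,8-diyn-1-one (fragment A) | C#CCC#CCCCC(=O)c1c(OCOC)cc(OCOC)cc1OCOC | intermediate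
13 | (S)-2-propyloxirane | CCC[C@H]1CO1 | starting material
14 | lithium acetylide–ethylenediamine complex | [Li+].[C-]#C.NCCN | starting material
15 | (S)-hept-1-yn-4-ol | CCC[C@H](O)CC#C | intermediate
16 | (S)-tert-butyl(hept-1-yn-4-yloxy)dimethylsilane | CCC[C@H](O[Si](C)(C)C(C)(C)C)CC#C | intermediate
17 | 4-chlorobut-2-yn-1-ol | OCC#CCCl | starting material
18 | silyloxyheptynyl copper acetylide (monovalent copper acetylide of 16) | CCC[C@H](O[Si](C)(C)C(C)(C)C)CC#C[Cu] | intermediate (not isolated)
19 | 4-iodobut-2-yn-1-ol | OCC#CCI | intermediate (not isolated)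
20 | (S)-8-(tert-butyldimethylsilyloxy)undeca-2,5-diyn-1-ol | CCC[C@H](O[Si](C)(C)C(C)(C)C)CC#CCC#CCO | intermediate
21 | (S)-1-bromo-8-(tert-butyldimethylsilyloxy)undeca-2,5-diyne (fragment B) | CCC[C@H](O[Si](C)(C)C(C)(C)C)CC#CCC#CCBr | intermediate
22 | fragment A copper acetylide (monovalent copper acetylide of 12) | [Cu]C#CCC#CCCCC(=O)c1c(OCOC)cc(OCOC)cc1OCOC | intermediate (not isolated)
23 | fragment B propargylic iodide, (S)-8-(tert-butyldimethylsilyloxy)-1-iodoundeca-2,5-diyne | CCC[C@H](O[Si](C)(C)C(C)(C)C)CC#CCC#CCI | intermediate (not isolated)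
24 | (S)-17-(tert-butyldimethylsilyloxy)-1-[2,4,6-tris(methoxymethoxy)phenyl]icosa-5,8,11,14-tetrayn-1-one | CCC[C@H](O[Si](C)(C)C(C)(C)C)CC#CCC#CCC#CCC#CCCCC(=O)c1c(OCOC)cc(OCOC)cc1OCOC | intermediate
25 | (S,5Z,8Z,11Z,14Z)-17-(tert-butyldimethylsilyloxy)-1-[2,4,6-tris(methoxymethoxy)phenyl]icosa-5,8,11,14-tetraen-1-one | CCC[C@H](O[Si](C)(C)C(C)(C)C)C/C=C\C/C=C\C/C=C\C/C=C\CCCC(=O)c1c(OCOC)cc(OCOC)cc1OCOC | intermediate
26 | (S,5Z,8Z,11Z,14Z)-17-hydroxy-1-(2,4,6-trihydroxyphenyl)icosa-5,8,11,14-tetraen-1-one | CCC[C@H](O)C/C=C\C/C=C\C/C=C\C/C=C\CCCC(=O)c1c(O)cc(O)cc1O | target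

**Step count and risks**

Total step count: 12. Longest linear sequence: 7 steps (steps 1, 3, 4, 5, 10, 11, 12; the sequences through step 2 and through steps 6–9 are equally long).

Steps most likely to fail:

1. Step 11 (fourfold semi-hydrogenation). Over-reduction of some double bonds can run alongside incomplete reduction of some triple bonds, giving mixtures that differ by two hydrogens and are hard to separate; partial Z-to-E isomerisation on the metal surface is also possible. The fallback sets out from 20 and 12 and comes back to the route at 25. Diynol 20 is semi-hydrogenated at this small, polar stage (H2, nickel boride from Ni(OAc)2·4H2O and NaBH4, ethylenediamine, EtOH; only two triple bonds, purification over AgNO3-impregnated silica) to (S,2Z,5Z)-8-(tert-butyldimethylsilyloxy)undeca-2,5-dien-1-ol F1. CBr4/PPh3 then converts F1 into (S,2Z,5Z)-1-bromo-8-(tert-butyldimethylsilyloxy)undeca-2,5-diene F2. Copper-mediated coupling of 12 with F2 (CuI, NaI, Cs2CO3, DMF; acetylide attack at the primary allylic carbon) forms the same C9–C10 bond and should give (S,11Z,14Z)-17-(tert-butyldimethylsilyloxy)-1-[2,4,6-tris(methoxymethoxy)phenyl]icosa-11,14-dien-5,8-diyn-1-one F3. The last hydrogenation then has only two triple bonds to reduce and leads to 25.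

2. Step 10 (fragment union). The terminal 1,4-diyne 12 can undergo base-induced prototropic isomerisation to allenic isomers before it couples; the acetylide can dimerise oxidatively; and attack at the far alkyne carbon would give an allene. The fallback sets out from 21 and 7 and comes back to the route at 24. It avoids the terminal skipped diyne altogether. Bromide 21 is coupled with prop-2-yn-1-ol (CuI, NaI, Cs2CO3, DMF), which makes the C9–C10 bond with a small, robust acetylide and gives (S)-11-(tert-butyldimethylsilyloxy)tetradeca-2,5,8-triyn-1-ol F4. CBr4/PPh3 converts F4 into (S)-1-bromo-11-(tert-butyldimethylsilyloxy)tetradeca-2,5,8-triyne F5. Coupling of F5 with the simple terminal alkyne 7 under the same copper conditions then joins the large fragments at C6–C7 and should give tetrayne 24.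

3. Step 3 (aryl ketone formation). Proton transfer from the terminal alkyne consumes aryllithium, the resulting lithium acetylide may attack the amide of a second molecule, and addition of the hindered aryllithium may stay incomplete. The fallback sets out from 2 (lithiated to 6 as before) and comes back to the route at 7; no acidic alkyne is present when the aryl–C1 bond is made. Aryllithium 6 is added to δ-valerolactone (THF, −78 °C) to give 5-hydroxy-1-[2,4,6-tris(methoxymethoxy)phenyl]pentan-1-one F6. Dess–Martin periodinane oxidises F6 to 5-oxo-5-[2,4,6-tris(methoxymethoxy)phenyl]pentanal F7. Ohira–Bestmann homologation of the aldehyde (dimethyl (1-diazo-2-oxopropyl)phosphonate, K2CO3, MeOH) then gives alkyne 7.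

Further compounds
F1 | step 11 | (S,2Z,5Z)-8-(tert-butyldimethylsilyloxy)undeca-2,5-dien-1-ol | CCC[C@H](O[Si](C)(C)C(C)(C)C)C/C=C\C/C=C\CO
F2 | step 11 | (S,2Z,5Z)-1-bromo-8-(tert-butyldimethylsilyloxy)undeca-2,5-diene | CCC[C@H](O[Si](C)(C)C(C)(C)C)C/C=C\C/C=C\CBr
F3 | step 11 | (S,11Z,14Z)-17-(tert-butyldimethylsilyloxy)-1-[2,4,6-tris(methoxymethoxy)phenyl]icosa-11,14-dien-5,8-diyn-1-one | CCC[C@H](O[Si](C)(C)C(C)(C)C)C/C=C\C/C=C\CC#CCC#CCCCC(=O)c1c(OCOC)cc(OCOC)cc1OCOC
F4 | step 10 | (S)-11-(tert-butyldimethylsilyloxy)tetradeca-2,5,8-triyn-1-ol | CCC[C@H](O[Si](C)(C)C(C)(C)C)CC#CCC#CCC#CCO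
F5 | step 10 | (S)-1-bromo-11-(tert-butyldimethylsilyloxy)tetradeca-2,5,8-triyne | CCC[C@H](O[Si](C)(C)C(C)(C)C)CC#CCC#CCC#CCBr
F6 | step 3 | 5-hydroxy-1-[2,4,6-tris(methoxymethoxy)phenyl]pentan-1-one | OCCCCC(=O)c1c(OCOC)cc(OCOC)cc1OCOC
F7 | step 3 | 5-oxo-5-[2,4,6-tris(methoxymethoxy)phenyl]pentanal | O=CCCCC(=O)c1c(OCOC)cc(OCOC)cc1OCOC
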